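## Retrosynthetic overview

1. The tetrahydrofuran is made last, by a transannular, water-terminated cascade of the (3R,4R,7R,8R)-bis-epoxide of a macrocyclic 3,7-diene; ketone reduction and the two acetates follow.
2. The ε-lactone is made before it, by attack of the C16 acrylic acid on C12 of an (11R,12R)-epoxide; C11 is then corrected through the 11-ketone, which also keeps C11 out of the cascade.
3. The 14-membered carbocycle is closed first, at C1–C2 (the bond a cembrene cyclase makes), by a C2 sulfonyl carbanion opening a Sharpless epoxy alcohol at C1 with inversion.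
4. The open chain comes from (2E,6E)-farnesyl phenyl sulfone and an isoprene-derived C5 chloroacetate; the two sulfones switch off the 3,4- and 7,8-olefins so that the terminal and 11,12-olefins are oxidised first.
5. Ring order: carbocycle, lactone, tetrahydrofuran. C1 comes from the Sharpless epoxide, C12, C3, C4, C7 and C8 from Shi epoxides, C11 from a CBS reduction.

Assumption: (E)-4-chloro-3-methylbut-2-en-1-yl acetate (the isoprene-derived C5 building block of industrial retinyl acetate manufacture) is bought; ring positions use cembrane numbering (C1 carries the side chain C15–C17; C18, C19, C20 are the methyls on C4, C8, C12).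

## Route

Step 1
Reactants: 1 (2E,6E)-farnesol
Product: 3 (2E,6E)-farnesyl phenyl sulfone, via farnesyl bromide 2 (not isolated)
Conditions: PBr3, Et2O, −10 °C; then PhSO2Na, DMF, rt
Reagents that add atoms: sodium benzenesulfinate, [Na+].[O-]S(=O)c1ccccc1
Why: Bromination of the primary allylic alcohol followed by SN2 S-alkylation of the sulfinate gives the allylic sulfone with both E-olefins intact and creates no stereocenter.

Step 2
Reactants: 3 (2E,6E)-farnesyl phenyl sulfone; 4 (E)-4-chloro-3-methylbut-2-en-1-yl acetate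
Product: 5 (2E,6E,10E)-3,7,11,15-tetramethyl-5-(phenylsulfonyl)hexadeca-2,6,10,14-tetraen-1-yl acetate (racemic at C5)
Conditions: n-BuLi, THF–HMPA, −78 °C; then 4, −78 → −20 °C
Reagents that add atoms: none
Why: Julia-type (Biellmann) alkylation in which the sulfonyl-stabilised allylic carbanion attacks the primary allylic chloride at its α-carbon by SN2 faster than it acylates on the acetate, forming the C5–C6 bond and leaving a sulfone next to the future 7,8-olefin; the sulfone-bearing carbon forms racemic and is later reduced to CH2.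

Step 3
Reactants: 5 (2E,6E,10E)-3,7,11,15-tetramethyl-5-(phenylsulfonyl)hexadeca-2,6,10,14-tetraen-1-yl acetate
Product: 6 (2E,6E,10E)-3,7,11,15-tetramethyl-1,5-bis(phenylsulfonyl)hexadeca-2,6,10,14-tetraene (racemic at C5)
Conditions: Pd(PPh3)4 (5 mol%), PhSO2Na, THF–MeOH, rt
Reagents that add atoms: sodium benzenesulfinate, [Na+].[O-]S(=O)c1ccccc1
Why: Tsuji–Trost allylic substitution in which zerovalent palladium ionises the allylic acetate and sulfinate adds to the less hindered terminus to give the linear E-allylic sulfone, the later ring-closing nucleophile; no stereocenter is formed.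

Step 4
Reactants: 6 (2E,6E,10E)-3,7,11,15-tetramethyl-1,5-bis(phenylsulfonyl)hexadeca-2,6,10,14-tetraene
Product: 7 (2E,6E,10E,14E)-2,6,10,14-tetramethyl-12,16-bis(phenylsulfonyl)hexadeca-2,6,10,14-tetraen-1-ol (racemic at C12)
Conditions: SeO2 (0.1 equiv), t-BuOOH, salicylic acid (0.1 equiv), CH2Cl2, rt
Reagents that add atoms: tert-butyl hydroperoxide, CC(C)(C)OO
Why: Riley allylic oxidation (ene reaction, then [2,3]-sigmatropic shift) takes the E-methyl of the terminal isopropylidene group, because the two olefins next to sulfonyl-bearing carbons are electron-poor and the internal 11,12-olefin is more hindered; no stereocenter is formed.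

Step 5
Reactants: 7 (2E,6E,10E,14E)-2,6,10,14-tetramethyl-12,16-bis(phenylsulfonyl)hexadeca-2,6,10,14-tetraen-1-ol
Product: 8 (2S,3S,6E,10E,14E)-2,3-epoxy-2,6,10,14-tetramethyl-12,16-bis(phenylsulfonyl)hexadeca-6,10,14-trien-1-ol (C12 epimers)
Conditions: Ti(OiPr)4 (10 mol%), L-(+)-diethyl tartrate (12 mol%), t-BuOOH, 4 Å sieves, CH2Cl2, −20 °C
Reagents that add atoms: tert-butyl hydroperoxide, CC(C)(C)OO
Why: Sharpless asymmetric epoxidation touches only the allylic alcohol, and the L-(+)-tartrate complex delivers oxygen to the face that gives the (2S,3S)-epoxy alcohol, whose C3 becomes C1 of the ring.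

Step 6
Reactants: 8 (2S,3S,6E,10E,14E)-2,3-epoxy-2,6,10,14-tetramethyl-12,16-bis(phenylsulfonyl)hexadeca-6,10,14-trien-1-ol
Product: 9 (2S,3S,6R,7R,10E,14E)-2,3:6,7-diepoxy-2,6,10,14-tetramethyl-12,16-bis(phenylsulfonyl)hexadeca-10,14-dien-1-ol (C12 epimers)
Conditions: D-fructose-derived Shi ketone (0.3 equiv), Oxone (2KHSO5·KHSO4·K2SO4), K2CO3 buffer (pH 10.5), Bu4NHSO4 (cat.), MeCN–CH2(OMe)2–H2O, 0 °C
Reagents that add atoms: potassium peroxymonosulfate (from Oxone), [K+].[O-]S(=O)(=O)OO
Why: Shi asymmetric epoxidation by the chiral dioxirane (spiro transition state) converts the one remaining electron-rich trisubstituted olefin into the (R,R)-epoxide under reagent control, while the sulfone-flanked olefins do not react.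

Step 7
Reactants: 9 (2S,3S,6R,7R,10E,14E)-2,3:6,7-diepoxy-2,6,10,14-tetramethyl-12,16-bis(phenylsulfonyl)hexadeca-10,14-dien-1-ol
Product: 10 (1R,11R,12R,15R)-11,12-epoxy-2,6-bis(phenylsulfonyl)cembra-3E,7E-diene-15,16-diol (epimer mixture at C2 and C6)
Conditions: LiN(SiMe3)2 (2.2 equiv), THF (2 mM), −78 → 0 °C; then H2O
Reagents that add atoms: none
Why: Intramolecular epoxide opening by a sulfonyl-stabilised allylic carbanion (the polarity-reversed counterpart of the cyclase step), in which the C2 carbanion attacks the secondary carbon of the lithium epoxy-alkoxide by SN2 with inversion, closing the 14-membered ring at C1–C2 and fixing C1, attack on the distal epoxide being disfavoured because it would give a 10- or 11-membered ring; C2 forms as an epimer mixture and is later reduced to CH2.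

Step 8
Reactants: 10 (1R,11R,12R,15R)-11,12-epoxy-2,6-bis(phenylsulfonyl)cembra-3E,7E-diene-15,16-diol
Product: 11 (1S,11R,12R,15R)-11,12-epoxycembra-3E,7E-diene-15,16-diol
Conditions: PdCl2(dppp) (10 mol%), LiBHEt3, THF, −40 → −20 °C
Reagents that add atoms: none
Why: Palladium-catalysed reductive desulfonylation (π-allylpalladium formation, hydride delivery to the sulfone-bearing, less substituted terminus) regenerates both E-trisubstituted olefins without migration, and the hindered trisubstituted epoxide should survive the borohydride at this temperature; no stereocenter changes (the C1 descriptor changes only through CIP priorities).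

Step 9
Reactants: 11 (1S,11R,12R,15R)-11,12-epoxycembra-3E,7E-diene-15,16-diol
Product: 12 (1S,11R,12R)-11,12-epoxy-16-norcembra-3E,7E-dien-15-one (methyl ketone on C1)
Conditions: NaIO4, THF–pH 7 buffer, 0 °C
Reagents that add atoms: none
Why: Malaprade glycol cleavage of the 1,2-diol gives the methyl ketone and formaldehyde under neutral conditions that spare the epoxide and do not epimerise C1.

Step 10
Reactants: 12 (1S,11R,12R)-11,12-epoxy-16-norcembra-3E,7E-dien-15-one
Product: 13 (1S,11R,12R)-11,12-epoxy-16-norcembra-3E,7E,15(17)-trien-15-yl trifluoromethanesulfonate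
Conditions: KN(SiMe3)2, THF, −78 °C; then PhNTf2
Reagents that add atoms: N-phenylbis(trifluoromethanesulfonimide), O=S(=O)(N(c1ccccc1)S(=O)(=O)C(F)(F)F)C(F)(F)F
Why: Kinetic enolisation removes a proton from the methyl group and not from the hindered C1 methine, and O-sulfonylation of the enolate gives the 1,1-disubstituted vinyl triflate with C1 unchanged.

Step 11
Reactants: 13 (1S,11R,12R)-11,12-epoxy-16-norcembra-3E,7E,15(17)-trien-15-yl trifluoromethanesulfonate
Product: 15 (1S,11R,12S)-11-hydroxycembra-3E,7E,15(17)-trien-16,12-olide, via epoxy acrylic acid 14 (not isolated)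
Conditions: Pd(OAc)2 (5 mol%), dppf, CO (1 atm), KOAc, DMF–H2O, 50 °C; then CSA (0.1 equiv), CH2Cl2, 0 °C
Reagents that add atoms: carbon monoxide, [C-]#[O+]; water, O
Why: Palladium-catalysed hydroxycarbonylation of the vinyl triflate gives the 2-substituted acrylic acid, and acid catalysis then makes the carboxyl group open the only epoxide at its tertiary carbon C12 with inversion (7-exo epoxide-opening lactonisation, the presumed biogenetic lactone formation), setting C12 as S and leaving the epoxide oxygen as the 11R hydroxyl.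

Step 12
Reactants: 15 (1S,11R,12S)-11-hydroxycembra-3E,7E,15(17)-trien-16,12-olide
Product: 16 (1S,12S)-11-oxocembra-3E,7E,15(17)-trien-16,12-olide
Conditions: Dess–Martin periodinane, CH2Cl2, rt
Reagents that add atoms: none
Why: Dess–Martin oxidation of the single free hydroxyl gives the 11-ketone, which erases the wrong C11 configuration and removes the hydroxyl that could otherwise attack the 7,8-epoxide in the next step.

Step 13
Reactants: 16 (1S,12S)-11-oxocembra-3E,7E,15(17)-trien-16,12-olide
Product: 18 (1S,3R,4S,7R,8S,12S)-4,7-epoxy-3,8-dihydroxy-11-oxocembr-15(17)-en-16,12-olide, via keto bis-epoxide 17 (not isolated)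
Conditions: D-fructose-derived Shi ketone (0.6 equiv), Oxone (2KHSO5·KHSO4·K2SO4), K2CO3 buffer (pH 10.5), Bu4NHSO4 (cat.), MeCN–CH2(OMe)2–H2O, 0 °C; then CSA (0.2 equiv), THF–H2O (10:1), 0 °C
Reagents that add atoms: potassium peroxymonosulfate (from Oxone), [K+].[O-]S(=O)(=O)OO; water, O
Why: Double Shi epoxidation gives the (3R,4R,7R,8R)-bis-epoxide under reagent control (the acrylate is too electron-poor to react), and acid then starts the transannular epoxide-opening cascade in which the 7,8-epoxide oxygen attacks the tertiary C4 of the protonated 3,4-epoxide (5-exo, inversion) and water opens the epoxonium ion at the tertiary C8 (inversion), so C3 (R) and C7 (R) are retained and C4 (S) and C8 (S) are set.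

Step 14
Reactants: 18 (1S,3R,4S,7R,8S,12S)-4,7-epoxy-3,8-dihydroxy-11-oxocembr-15(17)-en-16,12-olide
Product: 19 (1S,3R,4S,7R,8S,11S,12S)-4,7-epoxy-3,8,11-trihydroxycembr-15(17)-en-16,12-olide
Conditions: (R)-2-methyl-CBS-oxazaborolidine (0.2 equiv), catecholborane, toluene–CH2Cl2, −78 °C
Reagents that add atoms: none
Why: Corey–Bakshi–Shibata reduction in which the catalyst distinguishes the fully substituted C12 side from the C10 methylene side of the ketone, so the (R)-oxazaborolidine directs hydride to the face that gives the 11S alcohol, and catecholborane at −78 °C leaves the α-methylene lactone alone.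

Step 15
Reactants: 19 (1S,3R,4S,7R,8S,11S,12S)-4,7-epoxy-3,8,11-trihydroxycembr-15(17)-en-16,12-olide
Product: 20 (1S,3R,4S,7R,8S,11S,12S)-3,11-diacetoxy-4,7-epoxy-8-hydroxycembr-15(17)-en-16,12-olide (target CNP0343714.5)
Conditions: Ac2O, pyridine, DMAP (cat.), 0 °C → rt
Reagents that add atoms: acetic anhydride, CC(=O)OC(C)=O
Why: DMAP-catalysed acylation esterifies the two secondary hydroxyls at C3 and C11, whereas the tertiary C8 hydroxyl does not react under these conditions; no stereocenter is touched.

## Compound list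

1 | (2E,6E)-farnesol | CC(C)=CCC/C(C)=C/CC/C(C)=C/CO | starting material
2 | (2E,6E)-farnesyl bromide | CC(C)=CCC/C(C)=C/CC/C(C)=C/CBr | intermediate
3 | (2E,6E)-farnesyl phenyl sulfone | CC(C)=CCC/C(C)=C/CC/C(C)=C/CS(=O)(=O)c1ccccc1 | intermediate
4 | (E)-4-chloro-3-methylbut-2-en-1-yl acetate | ClC/C(C)=C/COC(C)=O | starting material
5 | (2E,6E,10E)-3,7,11,15-tetramethyl-5-(phenylsulfonyl)hexadeca-2,6,10,14-tetraen-1-yl acetate (racemic at C5) | CC(C)=CCC/C(C)=C/CC/C(C)=C/C(C/C(C)=C/COC(C)=O)S(=O)(=O)c1ccccc1 | intermediate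
6 | (2E,6E,10E)-3,7,11,15-tetramethyl-1,5-bis(phenylsulfonyl)hexadeca-2,6,10,14-tetraene (racemic at C5) | CC(C)=CCC/C(C)=C/CC/C(C)=C/C(C/C(C)=C/CS(=O)(=O)c1ccccc1)S(=O)(=O)c1ccccc1 | intermediate
7 | (2E,6E,10E,14E)-2,6,10,14-tetramethyl-12,16-bis(phenylsulfonyl)hexadeca-2,6,10,14-tetraen-1-ol (racemic at C12) | OC/C(C)=C/CC/C(C)=C/CC/C(C)=C/C(C/C(C)=C/CS(=O)(=O)c1ccccc1)S(=O)(=O)c1ccccc1 | intermediate
8 | (2S,3S,6E,10E,14E)-2,3-epoxy-2,6,10,14-tetramethyl-12,16-bis(phenylsulfonyl)hexadeca-6,10,14-trien-1-ol (C12 epimers) | OC[C@]1(C)O[C@H]1CC/C(C)=C/CC/C(C)=C/C(C/C(C)=C/CS(=O)(=O)c1ccccc1)S(=O)(=O)c1ccccc1 | intermediate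
9 | (2S,3S,6R,7R,10E,14E)-2,3:6,7-diepoxy-2,6,10,14-tetramethyl-12,16-bis(phenylsulfonyl)hexadeca-10,14-dien-1-ol (C12 epimers) | OC[C@]1(C)O[C@H]1CC[C@@]2(C)O[C@@H]2CC/C(C)=C/C(C/C(C)=C/CS(=O)(=O)c1ccccc1)S(=O)(=O)c1ccccc1 | intermediate
10 | (1R,11R,12R,15R)-11,12-epoxy-2,6-bis(phenylsulfonyl)cembra-3E,7E-diene-15,16-diol (epimer mixture at C2 and C6) | OC[C@](C)(O)[C@@H]1C(S(=O)(=O)c2ccccc2)/C=C(C)/CC(S(=O)(=O)c2ccccc2)/C=C(C)/CC[C@H]2O[C@]2(C)CC1 | intermediate
11 | (1S,11R,12R,15R)-11,12-epoxycembra-3E,7E-diene-15,16-diol | OC[C@](C)(O)[C@@H]1C/C=C(C)/CC/C=C(C)/CC[C@H]2O[C@]2(C)CC1 | intermediate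
12 | (1S,11R,12R)-11,12-epoxy-16-norcembra-3E,7E-dien-15-one | CC(=O)[C@@H]1C/C=C(C)/CC/C=C(C)/CC[C@H]2O[C@]2(C)CC1 | intermediate
13 | (1S,11R,12R)-11,12-epoxy-16-norcembra-3E,7E,15(17)-trien-15-yl trifluoromethanesulfonate | C=C(OS(=O)(=O)C(F)(F)F)[C@@H]1C/C=C(C)/CC/C=C(C)/CC[C@H]2O[C@]2(C)CC1 | intermediate
14 | (1S,11R,12R)-11,12-epoxycembra-3E,7E,15(17)-trien-16-oic acid | C=C(C(=O)O)[C@@H]1C/C=C(C)/CC/C=C(C)/CC[C@H]2O[C@]2(C)CC1 | intermediate
15 | (1S,11R,12S)-11-hydroxycembra-3E,7E,15(17)-trien-16,12-olide | C=C1C(=O)O[C@@]2(C)CC[C@H]1C/C=C(C)/CC/C=C(C)/CC[C@H]2O | intermediate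
16 | (1S,12S)-11-oxocembra-3E,7E,15(17)-trien-16,12-olide | C=C1C(=O)O[C@@]2(C)CC[C@H]1C/C=C(C)/CC/C=C(C)/CCC2=O | intermediate
17 | (1S,3R,4R,7R,8R,12S)-3,4:7,8-diepoxy-11-oxocembr-15(17)-en-16,12-olide | C=C1C(=O)O[C@@]2(C)CC[C@H]1C[C@H]3O[C@]3(C)CC[C@H]3O[C@]3(C)CCC2=O | intermediate
18 | (1S,3R,4S,7R,8S,12S)-4,7-epoxy-3,8-dihydroxy-11-oxocembr-15(17)-en-16,12-olide | C=C1C(=O)O[C@@]2(C)CC[C@H]1C[C@@H](O)[C@]1(C)CC[C@@H](O1)[C@@](C)(O)CCC2=O | intermediate
19 | (1S,3R,4S,7R,8S,11S,12S)-4,7-epoxy-3,8,11-trihydroxycembr-15(17)-en-16,12-olide | C=C1C(=O)O[C@@]2(C)CC[C@H]1C[C@@H](O)[C@]1(C)CC[C@@H](O1)[C@@](C)(O)CC[C@@H]2O | intermediate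
20 | (1S,3R,4S,7R,8S,11S,12S)-3,11-diacetoxy-4,7-epoxy-8-hydroxycembr-15(17)-en-16,12-olide (CNP0343714.5) | C=C1C(=O)O[C@@]2(C)CC[C@H]1C[C@@H](OC(C)=O)[C@]1(C)CC[C@@H](O1)[C@@](C)(O)CC[C@@H]2OC(C)=O | target

## Step count and weak points

Total step count: 15. Longest linear sequence: 15 steps (1 → 20); compound 4 enters in step 2.

**Step 7 (macrocyclisation).** The carbanion must close a 14-membered ring on a trisubstituted epoxide while a second epoxide is present. The fallback sets out from 8 and closes the ring before the second epoxidation, so that the Sharpless epoxide is the only electrophile: LiN(SiMe3)2 in dilute THF gives the epoxide-free macrocyclic diol bis-sulfone F1. The Shi epoxidation is then run on F1, whose 3,4- and 7,8-olefins are still switched off by the ring sulfones, and this comes back to the route at 10.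

**Step 8 (desulfonylation beside an epoxide).** LiBHEt3 may open the 11,12-epoxide. The fallback sets out from 10 and comes back at 11 by replacing hydride transfer with single-electron reductive cleavage: sodium amalgam (Na/Hg), Na2HPO4, MeOH–THF, −20 °C. This cannot open the epoxide and makes no new compound (F0), but positional olefin isomers from protonation of the allyl anions would have to be separated.

**Step 13 (double epoxidation and transannular cascade).** Water may hydrolyse the 3,4-epoxide directly before the 7,8-epoxide takes part, and facial control on the ring may be incomplete. The fallback sets out from 17, isolated after a buffered work-up, and runs the cascade without water: CF3CO2H in CH2Cl2 at −40 °C, so that only trifluoroacetate can end the epoxonium ion, gives the 8-O-trifluoroacetate F2. NaHCO3 in MeOH then removes the trifluoroacetyl group and comes back to the route at 18.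

Further compounds
F1 | step 7 | (1R,15R)-2,6-bis(phenylsulfonyl)cembra-3E,7E,11E-triene-15,16-diol (epimer mixture at C2 and C6) | OC[C@](C)(O)[C@@H]1C(S(=O)(=O)c2ccccc2)/C=C(C)/CC(S(=O)(=O)c2ccccc2)/C=C(C)/CC/C=C(C)/CC1
F0 | step 8 | none | none
F2 | step 13 | (1S,3R,4S,7R,8S,12S)-4,7-epoxy-3-hydroxy-11-oxo-8-(trifluoroacetoxy)cembr-15(17)-en-16,12-olide | C=C1C(=O)O[C@@]2(C)CC[C@H]1C[C@@H](O)[C@]1(C)CC[C@@H](O1)[C@@](C)(OC(=O)C(F)(F)F)CCC2=O
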